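(All constants stand for no real mixture; the rest is arithmetic.)

If Z runs ahead of the feed of E in larch, one ratio says what G loses to Q.

| setting | larch | elm | alder | birch | cedar |
|---|---|---|---|---|---|
| E | 0.25 M (fed, over 50 s) | 0.25 M | 0.25 M | 0.25 M (fed, over 12 s) | 0.25 M |
| X | 0.500 M | 0.500 M (fed, over 50 s) | 0.500 M | 0.500 M | 0.500 M (in portions, 3, over 50 s) |
| J | 0.0125 M | 0.0125 M | 0.0125 M | 0.0125 M | 0.0125 M |
| time | 1.5 min | 1.5 min | 1.5 min | 1.5 min | 1.5 min |
| remark | all else is in the flask from the start; the feed brings no volume worth counting | all else is in the flask from the start; the feed brings no volume worth counting | everything together at the start | all else is in the flask from the start; the feed brings no volume worth counting | first portion at the start, last at 50 s |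

- which flask leads in amount of G.Z, in percent of the E charged ("all alike" within 1.5 percentage points) (larch / elm / alder / birch / cedar / all alike)
- how much G.Z is there at the end, in percent of the E charged: larch
- how much G.Z is there at the end, in percent of the E charged: elm
- how much G.Z is there at the end, in percent of the E charged: alder
- how much G.Z is there at the end, in percent of the E charged: birch
- how much G.Z is there at the end, in percent of the E charged: cedar

    X → Z (k1 = 0.061 s⁻¹)
    G → Q (k2 = 0.022 s⁻¹)
    G + Z → G.Z (k3 = 6.0 M⁻¹ s⁻¹)
    E ⇌ G (K4 = 3.3, k4 = 0.31 s⁻¹)
    Z + J → Z.J (k5 = 0.031 M⁻¹ s⁻¹)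

I count in fractions of the E charge. G has two exits: it leaks to Q, or it takes Z and becomes G.Z.

In larch, X first supplies Z at a fraction per second of

0.122 s⁻¹, against 0.0200 s⁻¹ from the feed of E.

So Z outruns E. Once E is used, the excess of Z is

(0.500 M − 0.25 M) / 0.25 M = 100%.

J can take at most 5.00%, less than that excess, so I leave J out. I freeze Z at the excess, which makes capture pseudo-first-order.

The break-even Z is the level at which both exits run equally:

0.022 s⁻¹ / (6.0 M⁻¹ s⁻¹ × 0.25 M) = 1.47%.

The leak share, break-even Z over the sum of break-even Z and Z, is then

1.45%.

The weak link is the start, when Z is not yet at the excess. X takes 11.4 s to half pass into Z, and in that time 22.7% of the E goes in. I give that part half the excess, so its share is twice the frozen one. The reforged leak is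

1.45% × (1 + 22.7%) = 1.77%.

After the feed, 40.0 s remain, longer than the capture time of 0.667 s. So I commit to 98.2% of G.Z in larch. My reckoning stops there, because in elm X comes over 50 s and the excess is not frozen.

The forecast puts larch first at 98%, with birch 97%, alder 95%, cedar 75% and elm 72%, and says: “Feeding E slowly keeps G scarce against a growing excess of Z”.

The flasks give 98.5% of G.Z in larch, 96.8% in birch, 93.0% in alder, 76.5% in cedar and 71.4% in elm. Larch holds 1.51% of Q after 1.50 min, with Z at 98.3% of the E charge. In birch the feed takes 12 s, so the share of E that goes in during those 11.4 s grows to 95.0%. The leak share then gives 1.45% × (1 + 95.0%) = 2.83%. Birch holds 3.21% of Q after 1.50 min.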